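**Plan**

1. Retrosynthetic cuts, in order: the three phenolic O–CH2OMe bonds, then O1–C2 of ring C, then C3–C4 (vinyl anion plus ring A aldehyde), then the C5'–CH2 bond of the prenyl group.
2. Enabling feature: in ring C, C2 is an unsubstituted CH2 on O1, and C3 is a tertiary C–H between the C4 ketone and ring B. Cutting O1–C2 therefore leaves an achiral α-aryl enone (H2C2=C3(Ar)–C4=O) whose ring A phenol oxygen (the future O1, on C8a) sits ortho to the acyl group.
3. Forward order: rings A and B are bought. Ring B is brominated at C5', MOM-protected and prenylated, and its acetyl group becomes the C3 vinyllithium. This is joined to the ring A aldehyde carbon (C4) and the carbinol is oxidised. Ring C, the only ring made, closes in the penultimate step.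
4. Stereochemistry: C3 (R), the only stereocentre, is set when a chiral BINOL N-triflyl phosphoramide protonates one face of the C3=C4 enol formed by the ring closure. The last step only removes acetals.

Key step: step 8

Assumption: the sense of induction of this protonation cannot be predicted with confidence, so the catalyst enantiomer that gives the 3R ketone is chosen by a trial run.

**Step 1**
Reactants: 1 2',3'-dihydroxy-4'-methoxyacetophenone
Product: 2 1-(5-bromo-2,3-dihydroxy-4-methoxyphenyl)ethan-1-one
Conditions: NBS (1.0 equiv), MeCN, 0 °C, dark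
Reagents that add atoms: N-bromosuccinimide, O=C1CCC(=O)N1Br
Why: Electrophilic aromatic bromination should take C5', which is para to the 2'-OH, ortho to the 4'-OMe and meta to the acetyl group, whereas C6' is ortho to the acetyl group and activated only by the 3'-OH, in line with the behaviour of 2-hydroxy-4-methoxyacetophenones.

**Step 2**
Reactants: 2 1-(5-bromo-2,3-dihydroxy-4-methoxyphenyl)ethan-1-one
Product: 3 1-[5-bromo-4-methoxy-2,3-bis(methoxymethoxy)phenyl]ethan-1-one
Conditions: NaH (2.5 equiv), MOMCl (2.5 equiv), DMF, 0 °C → rt
Reagents that add atoms: chloromethyl methyl ether (MOMCl), COCCl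
Why: Williamson-type O-alkylation of both sodium phenoxides, including the chelated 2'-OH once NaH has deprotonated it, gives acetals that tolerate zerovalent palladium, n-BuLi and MnO2.

**Step 3**
Reactants: 3 1-[5-bromo-4-methoxy-2,3-bis(methoxymethoxy)phenyl]ethan-1-one; 4 tributyl(3-methylbut-2-enyl)stannane
Product: 5 1-[4-methoxy-2,3-bis(methoxymethoxy)-5-(3-methylbut-2-en-1-yl)phenyl]ethan-1-one
Conditions: 4 (1.3 equiv), Pd(PPh3)4 (5 mol%), degassed DMF, 100 °C
Reagents that add atoms: none
Why: Stille coupling (oxidative addition of the aryl bromide to zerovalent palladium, prenyl transfer from tin, reductive elimination from the less hindered σ-allyl complex) should give the linear prenyl arene under neutral conditions that leave the ketone and the MOM ethers untouched.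

**Step 4**
Reactants: 5 1-[4-methoxy-2,3-bis(methoxymethoxy)-5-(3-methylbut-2-en-1-yl)phenyl]ethan-1-one
Product: 6 (E)-2,4,6-triisopropylbenzenesulfonyl hydrazone of ketone 5
Conditions: TrisNHNH2 (1.1 equiv), PPTS (5 mol%), THF, rt
Reagents that add atoms: 2,4,6-triisopropylbenzenesulfonohydrazide, CC(C)c1cc(C(C)C)c(S(=O)(=O)NN)c(C(C)C)c1
Why: Condensation of the methyl ketone with the sulfonyl hydrazide gives the hydrazone with N–H syn to the methyl group, and the trisyl group is chosen because its blocked ortho positions rule out ring lithiation and speed up sulfinate loss in step 6.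

**Step 5**
Reactants: 7 2,4-dihydroxybenzaldehyde
Product: 8 2-hydroxy-4-(methoxymethoxy)benzaldehyde
Conditions: MOMCl (1.05 equiv), K2CO3 (1.2 equiv), acetone, 0 °C → rt
Reagents that add atoms: chloromethyl methyl ether (MOMCl), COCCl
Why: Selective Williamson O-alkylation works because the 2-OH is tied up in a hydrogen bond to the aldehyde and is the less acidic and less nucleophilic site, so one equivalent of MOMCl goes to the 4-OH.

**Step 6**
Reactants: 6 trisylhydrazone of ketone 5; 8 2-hydroxy-4-(methoxymethoxy)benzaldehyde
Product: 11 racemic 2-{1-hydroxy-2-[4-methoxy-2,3-bis(methoxymethoxy)-5-(3-methylbut-2-en-1-yl)phenyl]prop-2-en-1-yl}-5-(methoxymethoxy)phenol, via α-arylvinyllithium 9 (not isolated), via sodium phenolate 10 (not isolated)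
Conditions: 6, n-BuLi (2.1 equiv), THF, −78 → 0 °C, then −78 °C; 8 (1.2 equiv), NaH (1.2 equiv), THF, 0 °C in a second flask; 10 cannulated into 9, −78 → −20 °C; aq NH4Cl
Reagents that add atoms: none
Why: In this Shapiro reaction followed by 1,2-addition, n-BuLi removes the N–H and a syn methyl proton, loss of sulfinate and N2 on warming gives vinyllithium 9 (held by the 2'-OMOM oxygen), and 9 adds to the aldehyde of the pre-formed phenolate 10 so that no vinyllithium is lost to the O–H; the new carbinol centre forms as a racemate and is destroyed in step 7.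

**Step 7**
Reactants: 11 racemic phenol–allylic alcohol
Product: 12 1-[2-hydroxy-4-(methoxymethoxy)phenyl]-2-[4-methoxy-2,3-bis(methoxymethoxy)-5-(3-methylbut-2-en-1-yl)phenyl]prop-2-en-1-one
Conditions: activated MnO2 (20 equiv), CH2Cl2, 0 °C → rt; filtration through Celite, cold concentration, used at once
Reagents that add atoms: none
Why: MnO2 oxidation of a carbinol that is both benzylic and allylic is neutral and heterogeneous, spares the phenol, the prenyl alkene and the MOM ethers, and delivers the enone with its phenol already hydrogen-bonded to the new carbonyl and with no phenoxide ever formed next to the acceptor, which is why a silyl ether and its fluoride cleavage are avoided at this point.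

**Step 8**
Reactants: 12 2-hydroxyaryl α-aryl vinyl ketone
Product: 14 (3R)-3-[4-methoxy-2,3-bis(methoxymethoxy)-5-(3-methylbut-2-en-1-yl)phenyl]-7-(methoxymethoxy)-2,3-dihydro-4H-chromen-4-one, via enol 13 (not isolated)
Conditions: 3,3'-bis(2,4,6-triisopropylphenyl)-1,1'-binaphthyl-2,2'-diyl N-(trifluoromethylsulfonyl)phosphoramide (10 mol%, the enantiomer that delivers the 3R ketone), toluene (0.02 M), −60 °C, acid-washed glassware; cold filtration through silica
Reagents that add atoms: none
Why: Proposed new method: the acidic N–H of the phosphoramide takes over the C4 carbonyl from the internal hydrogen bond while the P=O oxygen accepts the freed phenol O–H, so that after rotation about the aryl–C4 bond the ring A oxygen adds to the unsubstituted CH2 terminus, forming O1–C2 and the C3=C4 enol 13, which stays paired with the catalyst and takes its proton at C3 while handing back its own O–H proton. The closest known reaction types are conjugate addition–enantioselective protonation of α-substituted acceptors, Nazarov cyclisation–enantioselective protonation with the same catalyst family, and chiral Brønsted acid protonation of silyl enol ethers of 2-aryl cyclic ketones; an oxa-Michael closure to a 3-arylchroman-4-one with catalytic control at C3 is not known. Ring C closes in the 6-endo-trig mode, which the flat aryl ketone tether and the open, strongly polarised methylene carbon permit. The R configuration at C3 is controlled by the catalyst alone: its two 2,4,6-triisopropylphenyl groups shield one face of the bound enol, and ring B, twisted out of the enol plane by its 2'-OMOM group, gives the pocket a large substituent to discriminate. The step needs chemoselectivity, secured because the hydroxyl on the future C8a is the only free O–H (all other phenols are MOM ethers), and it needs the catalysed path to outrun racemic background closure, secured by the chelated and weakly nucleophilic phenol, toluene, −60 °C and the absence of base. Under these cold acidic conditions 14 should not re-enolise, because the planar enol suffers allylic strain between ring B and the C4 oxygen.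

**Step 9**
Reactants: 14 (3R)-tri-O-MOM isoflavanone
Product: 15 (3R)-3-[2,3-dihydroxy-4-methoxy-5-(3-methylbut-2-en-1-yl)phenyl]-7-hydroxy-2,3-dihydro-4H-chromen-4-one (target)
Conditions: conc. aq HCl (to 0.5 M), MeOH, 0 °C → rt, stopped as soon as the last MOM ether is gone
Reagents that add atoms: none
Why: Acid-catalysed transacetalisation of aryl MOM ethers to dimethoxymethane is the usual unmasking in prenylated 2'-hydroxyisoflavanone chemistry, the prenyl group has only OMe and H as ortho neighbours so no chroman can form, and dilute acid at or below rt should outpace the slower acid-catalysed enolisation at C3, so that the R configuration is carried into 15.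

**Compound list**

1 | 2',3'-dihydroxy-4'-methoxyacetophenone | COc1ccc(C(C)=O)c(O)c1O | starting material
2 | 1-(5-bromo-2,3-dihydroxy-4-methoxyphenyl)ethan-1-one | COc1c(Br)cc(C(C)=O)c(O)c1O | intermediate
3 | 1-[5-bromo-4-methoxy-2,3-bis(methoxymethoxy)phenyl]ethan-1-one | COc1c(Br)cc(C(C)=O)c(OCOC)c1OCOC | intermediate
4 | tributyl(3-methylbut-2-enyl)stannane | CCCC[Sn](CCCC)(CCCC)CC=C(C)C | starting material
5 | 1-[4-methoxy-2,3-bis(methoxymethoxy)-5-(3-methylbut-2-en-1-yl)phenyl]ethan-1-one | COc1c(CC=C(C)C)cc(C(C)=O)c(OCOC)c1OCOC | intermediate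
6 | (E)-2,4,6-triisopropylbenzenesulfonyl hydrazone of 5 | COc1c(CC=C(C)C)cc(/C(C)=N/NS(=O)(=O)c2c(C(C)C)cc(C(C)C)cc2C(C)C)c(OCOC)c1OCOC | intermediate
7 | 2,4-dihydroxybenzaldehyde | O=Cc1ccc(O)cc1O | starting material
8 | 2-hydroxy-4-(methoxymethoxy)benzaldehyde | COCOc1ccc(C=O)c(O)c1 | intermediate
9 | 1-[4-methoxy-2,3-bis(methoxymethoxy)-5-(3-methylbut-2-en-1-yl)phenyl]ethenyllithium | [Li]C(=C)c1cc(CC=C(C)C)c(OC)c(OCOC)c1OCOC | intermediate
10 | sodium 2-formyl-5-(methoxymethoxy)phenolate | COCOc1ccc(C=O)c([O-])c1.[Na+] | intermediate
11 | racemic 2-{1-hydroxy-2-[4-methoxy-2,3-bis(methoxymethoxy)-5-(3-methylbut-2-en-1-yl)phenyl]prop-2-en-1-yl}-5-(methoxymethoxy)phenol | COc1c(CC=C(C)C)cc(C(=C)C(O)c2ccc(OCOC)cc2O)c(OCOC)c1OCOC | intermediate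
12 | 1-[2-hydroxy-4-(methoxymethoxy)phenyl]-2-[4-methoxy-2,3-bis(methoxymethoxy)-5-(3-methylbut-2-en-1-yl)phenyl]prop-2-en-1-one | COc1c(CC=C(C)C)cc(C(=C)C(=O)c2ccc(OCOC)cc2O)c(OCOC)c1OCOC | intermediate
13 | 3-[4-methoxy-2,3-bis(methoxymethoxy)-5-(3-methylbut-2-en-1-yl)phenyl]-7-(methoxymethoxy)-2H-chromen-4-ol (enol) | COc1c(CC=C(C)C)cc(C2=C(O)c3ccc(OCOC)cc3OC2)c(OCOC)c1OCOC | intermediate
14 | (3R)-3-[4-methoxy-2,3-bis(methoxymethoxy)-5-(3-methylbut-2-en-1-yl)phenyl]-7-(methoxymethoxy)-2,3-dihydro-4H-chromen-4-one | COc1c(CC=C(C)C)cc([C@@H]2COc3cc(OCOC)ccc3C2=O)c(OCOC)c1OCOC | intermediate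
15 | (3R)-3-[2,3-dihydroxy-4-methoxy-5-(3-methylbut-2-en-1-yl)phenyl]-7-hydroxy-2,3-dihydro-4H-chromen-4-one | COc1c(CC=C(C)C)cc([C@@H]2COc3cc(O)ccc3C2=O)c(O)c1O | target

**Step count**

Total step count: 9.
Longest linear sequence: 8 steps (1 → 2 → 3 → 5 → 6 → 11 → 12 → 14 → 15). Step 5 is the only side branch.

**Steps most likely to fail**

**Step 8.** Two processes would lower the enantiomeric purity. One is ring closure without the catalyst, on surfaces or already while 12 is being handled. The other is poor facial selectivity of the proton transfer.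

The fallback sets out from 12 and comes back at 14, and it separates ring closure from the stereo-defining event.
- 12 is closed deliberately with catalytic Et3N in CH2Cl2 to the racemic tri-O-MOM isoflavanone F1.
- Soft enolisation with TMSOTf and Et3N in CH2Cl2 at 0 °C gives the 4-(trimethylsilyloxy)-2H-chromene F2.
- F2 is treated in toluene with phenol (1.1 equiv) as the achiral proton source and a catalytic BINOL-derived N-triflyl thiophosphoramide (P=S in place of P=O, same 3,3'-aryl groups). This is the established catalytic enantioselective protonation of silyl enol ethers of 2-aryl cyclic ketones, and it should give 14.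

**Step 6.** Three processes may interfere:
- competing deprotonation of the benzylic–allylic CH2 of the prenyl group;
- protonation of the vinyllithium during the warm-up;
- sluggish addition to the electron-rich phenolate aldehyde.

The fallback sets out from 5 and 8 and comes back at 11. It replaces the organolithium by an organochromium reagent.
- 5 is converted with KN(SiMe3)2 and PhNTf2 in THF at −78 °C into the 1-arylvinyl triflate F3.
- 8 is silylated with TBSCl and imidazole in DMF to the O-TBS aldehyde F4.
- Nozaki–Hiyama–Kishi coupling of F3 with F4 (CrCl2 4 equiv, NiCl2 2 mol%, DMF, rt) gives the O-TBS allylic alcohol F5.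
- Bu4NF in THF at 0 °C frees the phenol at the alcohol oxidation level, where a phenoxide can do no harm, and gives 11.

**Step 9.** Three processes may interfere:
- erosion of the C3 configuration by acid-catalysed enolisation;
- attack of the liberated 2'-OH on C4 with loss of water;
- Markovnikov addition of methanol to the prenyl alkene.

The fallback sets out from 14 and comes back at 15. It avoids protic acid altogether by exchanging the protecting groups.
- TESOTf and 2,2'-bipyridyl in CH2Cl2 at 0 °C, a known direct conversion of aryl MOM ethers into aryl silyl ethers, give the (3R)-tris(triethylsilyl) ether F6.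
- Et3N·3HF in THF at 0 °C then cleaves the three silyl ethers under buffered conditions to give 15.

**Further compounds**

F1 | step 8 | racemic 3-[4-methoxy-2,3-bis(methoxymethoxy)-5-(3-methylbut-2-en-1-yl)phenyl]-7-(methoxymethoxy)-2,3-dihydro-4H-chromen-4-one | COc1c(CC=C(C)C)cc(C2COc3cc(OCOC)ccc3C2=O)c(OCOC)c1OCOC
F2 | step 8 | 3-[4-methoxy-2,3-bis(methoxymethoxy)-5-(3-methylbut-2-en-1-yl)phenyl]-7-(methoxymethoxy)-4-(trimethylsilyloxy)-2H-chromene | COc1c(CC=C(C)C)cc(C2=C(O[Si](C)(C)C)c3ccc(OCOC)cc3OC2)c(OCOC)c1OCOC
F3 | step 6 | 1-[4-methoxy-2,3-bis(methoxymethoxy)-5-(3-methylbut-2-en-1-yl)phenyl]ethenyl trifluoromethanesulfonate | COc1c(CC=C(C)C)cc(C(=C)OS(=O)(=O)C(F)(F)F)c(OCOC)c1OCOC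
F4 | step 6 | 2-(tert-butyldimethylsilyloxy)-4-(methoxymethoxy)benzaldehyde | COCOc1ccc(C=O)c(O[Si](C)(C)C(C)(C)C)c1
F5 | step 6 | racemic 1-[2-(tert-butyldimethylsilyloxy)-4-(methoxymethoxy)phenyl]-2-[4-methoxy-2,3-bis(methoxymethoxy)-5-(3-methylbut-2-en-1-yl)phenyl]prop-2-en-1-ol | COc1c(CC=C(C)C)cc(C(=C)C(O)c2ccc(OCOC)cc2O[Si](C)(C)C(C)(C)C)c(OCOC)c1OCOC
F6 | step 9 | (3R)-3-[4-methoxy-5-(3-methylbut-2-en-1-yl)-2,3-bis(triethylsilyloxy)phenyl]-7-(triethylsilyloxy)-2,3-dihydro-4H-chromen-4-one | COc1c(CC=C(C)C)cc([C@@H]2COc3cc(O[Si](CC)(CC)CC)ccc3C2=O)c(O[Si](CC)(CC)CC)c1O[Si](CC)(CC)CC
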